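**Retrosynthetic overview**

1. The target is an upper flavan-3-ol unit (benzo ring A, pyran ring C, catechol ring B; 2S,3S,4R, all-cis) bonded from C4 of ring C to C8 of ring D of a (2R,3R,4S)-flavan-3,4-diol lower unit (benzo ring D, pyran ring F, catechol ring E); lower-unit atoms are written C4(F), C8(D) and so on. The last disconnections are the nine benzyl ethers and then the C4(F) hydroxyl (benzylic oxidation, trans to O3(F)).
2. The plan rests on the O1–C8a aryl ether bond of ring C, which lies beside C4 and its ring D substituent. Removing O1 (Baeyer–Villiger retron) turns the ring C lactone, a 4-aryl-3,4-dihydrocoumarin, into a 3-aryl-4,6-bis(benzyloxy)indan-1-one whose benzylic carbon is already C4.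
3. Between lactone and flavan: the lactone carbonyl is C2 and receives ring B by Suzuki coupling of the ketene acetal phosphate; hydroboration anti to ring D sets C2; oxidation and bulky-hydride reduction set C3 cis to both aryl groups.
4. The indanone comes from a ligand-controlled reductive Heck closure of a 2'-bromochalcone, itself from a Claisen–Schmidt union of 8-formyl-penta-O-benzylepicatechin with 2-bromo-3,5-bis(benzyloxy)acetophenone.
5. Ring order: D, F and E come with (−)-epicatechin and A with the acetophenone; the five-membered carbocycle is closed in step 7 and enlarged to ring C in step 8; ring B is attached in step 10.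

Key step: step 8

Assumption: in step 7 (R)-BINAP is taken as the ligand hand that leads to the (3R)-indanone; the face is chosen by the catalyst, so the (S)-ligand takes its place if the opposite sense is met. 3,5-Bis(benzyloxy)acetophenone and 3,4-bis(benzyloxy)phenylboronic acid are taken as catalogue compounds.

**Route**

Step 1
Reactants: 1 (−)-epicatechin
Product: 2 5,7,3',4'-tetra-O-benzyl-(−)-epicatechin
Conditions: BnBr (4.4 equiv), K2CO3, DMF, 0 °C to rt
Reagents that add atoms: benzyl bromide, BrCc1ccccc1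
Why: Williamson etherification in which carbonate deprotonates only the four phenols, so the secondary 3-OH and the C2/C3 centres are left as they are.

Step 2
Reactants: 2 5,7,3',4'-tetra-O-benzyl-(−)-epicatechin
Product: 3 3,5,7,3',4'-penta-O-benzyl-(−)-epicatechin
Conditions: NaH, BnBr, n-Bu4NI (cat.), DMF, 0 °C to rt
Reagents that add atoms: benzyl bromide, BrCc1ccccc1
Why: Williamson etherification of the secondary alkoxide; with every phenol already capped, base-induced opening of ring C at C2 through a quinone methide cannot occur.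

Step 3
Reactants: 3 3,5,7,3',4'-penta-O-benzyl-(−)-epicatechin
Product: 4 8-bromo-3,5,7,3',4'-penta-O-benzylepicatechin
Conditions: NBS (1.0 equiv), CH2Cl2, −40 °C to rt
Reagents that add atoms: N-bromosuccinimide, O=C1CCC(=O)N1Br
Why: Electrophilic aromatic bromination of the trioxygenated benzo ring, which in fully etherified flavan-3-ols goes to C8 in preference to C6 and leaves the less activated catechol ring alone.

Step 4
Reactants: 4 8-bromo-3,5,7,3',4'-penta-O-benzylepicatechin
Product: 6 8-formyl-3,5,7,3',4'-penta-O-benzylepicatechin, via 8-lithio-3,5,7,3',4'-penta-O-benzylepicatechin 5 (not isolated)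
Conditions: n-BuLi, THF, −78 °C; then DMF, −78 to 0 °C; H2O
Reagents that add atoms: n-butyllithium, [Li]CCCC (lithium of 5); N,N-dimethylformamide, CN(C)C=O (formyl group)
Why: Bromine–lithium exchange at −78 °C is faster than deprotonation of any benzylic ether methylene, and the aryllithium is formylated by DMF (Bouveault aldehyde synthesis).

Step 5
Reactants: 7 3,5-bis(benzyloxy)acetophenone
Product: 8 2-bromo-3,5-bis(benzyloxy)acetophenone
Conditions: NBS (1.05 equiv), MeCN, 0 °C to rt
Reagents that add atoms: N-bromosuccinimide, O=C1CCC(=O)N1Br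
Why: Electrophilic aromatic bromination in a polar solvent goes to C2, para to one ether and ortho to the other, and not to the more hindered C4 between the two ethers or to the acetyl methyl group.

Step 6
Reactants: 6 8-formyl-3,5,7,3',4'-penta-O-benzylepicatechin; 8 2-bromo-3,5-bis(benzyloxy)acetophenone
Product: 9 (E)-1-[2-bromo-3,5-bis(benzyloxy)phenyl]-3-(3,5,7,3',4'-penta-O-benzylepicatechin-8-yl)prop-2-en-1-one
Conditions: KOH, EtOH/THF, rt
Reagents that add atoms: none
Why: Claisen–Schmidt condensation between the only enolisable partner (methyl ketone 8) and the non-enolisable aldehyde 6, the dehydration giving the conjugated (E)-enone.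

Step 7
Reactants: 9 (E)-1-[2-bromo-3,5-bis(benzyloxy)phenyl]-3-(3,5,7,3',4'-penta-O-benzylepicatechin-8-yl)prop-2-en-1-one
Product: 10 (3R)-4,6-bis(benzyloxy)-3-(3,5,7,3',4'-penta-O-benzylepicatechin-8-yl)indan-1-one
Conditions: Pd(OAc)2 (10 mol %), (R)-BINAP (12 mol %), HCO2Na (added slowly), DMF, 80 °C
Reagents that add atoms: none
Why: Intramolecular asymmetric reductive Heck cyclisation, in which zerovalent palladium inserts into the C–Br bond, the aryl group adds to the enone β-carbon (formal 5-endo-trig, giving a palladium enolate) and formate reduces the enolate in place of β-hydride elimination; the enone face is chosen by the (R)-BINAP-bound palladium, which sets the new benzylic centre as (R).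

Step 8
Reactants: 10 (3R)-4,6-bis(benzyloxy)-3-(3,5,7,3',4'-penta-O-benzylepicatechin-8-yl)indan-1-one
Product: 12 (4R)-5,7-bis(benzyloxy)-4-(3,5,7,3',4'-penta-O-benzylepicatechin-8-yl)-3,4-dihydrocoumarin, via Criegee adduct 11 (not isolated)
Conditions: m-CPBA (3 equiv), NaHCO3, CH2Cl2, 0 °C to rt
Reagents that add atoms: m-chloroperbenzoic acid, OOC(=O)c1cccc(Cl)c1
Why: Baeyer–Villiger oxidation: the peracid adds to the C1 carbonyl to give adduct 11, in which the ring A carbon C7a shifts from C1 to the nearer peroxide oxygen with retention while 3-chlorobenzoate leaves, so the oxygen that becomes O1 enters between ring A and the carbonyl. The closest known reaction type is the peracid ring expansion of indan-1-ones to 3,4-dihydrocoumarins by aryl migration. Ring C is closed by ring enlargement and not by cyclisation: the concerted 1,2-shift turns the five-membered carbocycle into the six-membered lactone and forms the O1–C8a bond. No stereocentre is made; the benzylic centre from step 7 lies two bonds from the reacting carbon, never becomes cationic and is carried over as C4 (R). The step needs migration of C7a over the C2 methylene and attack at the ketone in preference to the electron-rich rings: the first rests only on the higher migratory aptitude of an aryl carbon over a primary alkyl carbon (the two benzyloxy groups are meta to C7a and give no help, which is why the risk of the route sits here), the second on the NaHCO3 buffer, the low temperature and the fact that the ethers, being meta to the carbonyl, do not deactivate it by conjugation.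

Step 9
Reactants: 12 (4R)-5,7-bis(benzyloxy)-4-(3,5,7,3',4'-penta-O-benzylepicatechin-8-yl)-3,4-dihydrocoumarin
Product: 13 (4R)-5,7-bis(benzyloxy)-4-(3,5,7,3',4'-penta-O-benzylepicatechin-8-yl)-4H-chromen-2-yl diphenyl phosphate
Conditions: KN(SiMe3)2 (1.1 equiv, added to lactone and chlorophosphate), (PhO)2P(O)Cl, HMPA, THF, −78 °C
Reagents that add atoms: diphenyl chlorophosphate, O=P(Cl)(Oc1ccccc1)Oc1ccccc1
Why: Ketene acetal phosphate formation by O-phosphorylation of the lactone enolate, trapped as it forms at −78 °C so that ring opening to a ketene cannot compete; only the C3 methylene is α to the carbonyl, so C4 is untouched.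

Step 10
Reactants: 13 (4R)-5,7-bis(benzyloxy)-4-(3,5,7,3',4'-penta-O-benzylepicatechin-8-yl)-4H-chromen-2-yl diphenyl phosphate; 14 3,4-bis(benzyloxy)phenylboronic acid
Product: 15 (4R)-2-[3,4-bis(benzyloxy)phenyl]-5,7-bis(benzyloxy)-4-(3,5,7,3',4'-penta-O-benzylepicatechin-8-yl)-4H-chromene
Conditions: Pd(PPh3)4 (10 mol %), 2 M aq. Na2CO3, DME, 60 °C
Reagents that add atoms: none
Why: Suzuki–Miyaura coupling, in which zerovalent palladium inserts into the C2–O bond of the ketene acetal phosphate and transmetalation and reductive elimination attach ring B at C2; the carbonate base is too weak to remove the C4 hydrogen.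

Step 11
Reactants: 15 (4R)-2-[3,4-bis(benzyloxy)phenyl]-5,7-bis(benzyloxy)-4-(3,5,7,3',4'-penta-O-benzylepicatechin-8-yl)-4H-chromene
Product: 17 (2S,3R,4R)-2-[3,4-bis(benzyloxy)phenyl]-5,7-bis(benzyloxy)-4-(3,5,7,3',4'-penta-O-benzylepicatechin-8-yl)chroman-3-ol, via C3 alkylborane 16 (not isolated)
Conditions: BH3·THF, THF, 0 °C to rt; then H2O2, aq. NaOH, 0 °C
Reagents that add atoms: borane (as BH3·THF), B (boron of 16); hydrogen peroxide, OO (oxygen at C3)
Why: Hydroboration–oxidation of the enol ether, in which boron goes to C3 (β to O1) and hydrogen to C2 in a syn addition on the face away from ring D at C4, so C2 is set (S) with ring B cis to ring D and the C3 oxygen, introduced with retention, is trans to both (3R).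

Step 12
Reactants: 17 (2S,3R,4R)-2-[3,4-bis(benzyloxy)phenyl]-5,7-bis(benzyloxy)-4-(3,5,7,3',4'-penta-O-benzylepicatechin-8-yl)chroman-3-ol
Product: 18 (2S,4R)-2-[3,4-bis(benzyloxy)phenyl]-5,7-bis(benzyloxy)-4-(3,5,7,3',4'-penta-O-benzylepicatechin-8-yl)chroman-3-one
Conditions: Dess–Martin periodinane, NaHCO3, CH2Cl2, rt
Reagents that add atoms: none
Why: Dess–Martin oxidation gives the C3 ketone under nearly neutral conditions, which avoids enolisation at the benzylic C2 and C4 positions (a planar enol toward C4 would also force ring D against the C5 benzyloxy group).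

Step 13
Reactants: 18 (2S,4R)-2-[3,4-bis(benzyloxy)phenyl]-5,7-bis(benzyloxy)-4-(3,5,7,3',4'-penta-O-benzylepicatechin-8-yl)chroman-3-one
Product: 19 (2S,3S,4R)-2-[3,4-bis(benzyloxy)phenyl]-5,7-bis(benzyloxy)-4-(3,5,7,3',4'-penta-O-benzylepicatechin-8-yl)chroman-3-ol
Conditions: LiBH(s-Bu)3, LiBr, THF, −78 °C; then aq. NaOH, H2O2, 0 °C
Reagents that add atoms: none
Why: Ketone reduction by a bulky borohydride, which approaches C3 on the face away from the two cis aryl groups (equatorial attack) and so gives the axial (3S) alcohol cis to ring B and ring D, as in the known conversion of benzylated 2,3-trans flavan-3-ols into their 2,3-cis isomers.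

Step 14
Reactants: 19 (2S,3S,4R)-2-[3,4-bis(benzyloxy)phenyl]-5,7-bis(benzyloxy)-4-(3,5,7,3',4'-penta-O-benzylepicatechin-8-yl)chroman-3-ol
Product: 20 (2S,3S,4R)-2-[3,4-bis(benzyloxy)phenyl]-5,7-bis(benzyloxy)-4-[(4S)-4-hydroxy-3,5,7,3',4'-penta-O-benzylepicatechin-8-yl]chroman-3-ol
Conditions: DDQ (1.5 equiv), CH2Cl2/H2O (18:1), 0 °C to rt
Reagents that add atoms: water, O
Why: Benzylic oxidation in which DDQ takes hydride from the C4(F) methylene, activated by the three oxygens of ring D, and water captures the cation on the face opposite the 3-benzyloxy group of ring F to give the trans (4S) alcohol; the upper C4–H is a methine buried between two ortho-disubstituted arenes and should react more slowly.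

Step 15
Reactants: 20 (2S,3S,4R)-2-[3,4-bis(benzyloxy)phenyl]-5,7-bis(benzyloxy)-4-[(4S)-4-hydroxy-3,5,7,3',4'-penta-O-benzylepicatechin-8-yl]chroman-3-ol
Product: 21 (2R,3R,4S)-2-(3,4-dihydroxyphenyl)-8-[(2S,3S,4R)-2-(3,4-dihydroxyphenyl)-3,5,7-trihydroxychroman-4-yl]chromane-3,4,5,7-tetrol (CNP0114173.1)
Conditions: H2 (1 atm), Pd(OH)2/C, THF/MeOH/H2O, rt, stopped at complete debenzylation
Reagents that add atoms: none
Why: Hydrogenolysis of the nine benzyl ethers (eight aryl, one alkyl); in a neutral medium the benzylic C4(F)–OH and the C4–C8(D) bond, which are cleaved only slowly without acid, should be kept.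

**Compound list**

1 | (−)-epicatechin | Oc1cc(O)c2c(c1)O[C@H](c1ccc(O)c(O)c1)[C@H](O)C2 | starting material
2 | 5,7,3',4'-tetra-O-benzyl-(−)-epicatechin | c1c(OCc9ccccc9)cc(OCc9ccccc9)c2c1O[C@H](c1ccc(OCc9ccccc9)c(OCc9ccccc9)c1)[C@H](O)C2 | intermediate
3 | 3,5,7,3',4'-penta-O-benzyl-(−)-epicatechin | c1c(OCc9ccccc9)cc(OCc9ccccc9)c2c1O[C@H](c1ccc(OCc9ccccc9)c(OCc9ccccc9)c1)[C@H](OCc9ccccc9)C2 | intermediate
4 | 8-bromo-3,5,7,3',4'-penta-O-benzylepicatechin | Brc1c(OCc9ccccc9)cc(OCc9ccccc9)c2c1O[C@H](c1ccc(OCc9ccccc9)c(OCc9ccccc9)c1)[C@H](OCc9ccccc9)C2 | intermediate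
5 | 8-lithio-3,5,7,3',4'-penta-O-benzylepicatechin | [Li]c1c(OCc9ccccc9)cc(OCc9ccccc9)c2c1O[C@H](c1ccc(OCc9ccccc9)c(OCc9ccccc9)c1)[C@H](OCc9ccccc9)C2 | intermediate
6 | 8-formyl-3,5,7,3',4'-penta-O-benzylepicatechin | O=Cc1c(OCc9ccccc9)cc(OCc9ccccc9)c2c1O[C@H](c1ccc(OCc9ccccc9)c(OCc9ccccc9)c1)[C@H](OCc9ccccc9)C2 | intermediate
7 | 3,5-bis(benzyloxy)acetophenone | CC(=O)c1cc(OCc9ccccc9)cc(OCc9ccccc9)c1 | starting material
8 | 2-bromo-3,5-bis(benzyloxy)acetophenone | CC(=O)c1cc(OCc9ccccc9)cc(OCc9ccccc9)c1Br | intermediate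
9 | (E)-2'-bromochalcone from 6 and 8 | O=C(/C=C/c1c(OCc9ccccc9)cc(OCc9ccccc9)c2c1O[C@H](c1ccc(OCc9ccccc9)c(OCc9ccccc9)c1)[C@H](OCc9ccccc9)C2)c1cc(OCc9ccccc9)cc(OCc9ccccc9)c1Br | intermediate
10 | (3R)-3-aryl-4,6-bis(benzyloxy)indan-1-one (aryl = penta-O-benzylepicatechin-8-yl) | O=C1C[C@@H](c3c(OCc9ccccc9)cc(OCc9ccccc9)c4c3O[C@H](c3ccc(OCc9ccccc9)c(OCc9ccccc9)c3)[C@H](OCc9ccccc9)C4)c2c(OCc9ccccc9)cc(OCc9ccccc9)cc12 | intermediate
11 | Criegee adduct of 10 (1-hydroxy-1-(3-chlorobenzoylperoxy)indane, either configuration at C1) | OC1(OOC(=O)c8cccc(Cl)c8)C[C@@H](c3c(OCc9ccccc9)cc(OCc9ccccc9)c4c3O[C@H](c3ccc(OCc9ccccc9)c(OCc9ccccc9)c3)[C@H](OCc9ccccc9)C4)c2c(OCc9ccccc9)cc(OCc9ccccc9)cc12 | intermediate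
12 | (4R)-4-aryl-5,7-bis(benzyloxy)-3,4-dihydrocoumarin | O=C1C[C@@H](c3c(OCc9ccccc9)cc(OCc9ccccc9)c4c3O[C@H](c3ccc(OCc9ccccc9)c(OCc9ccccc9)c3)[C@H](OCc9ccccc9)C4)c2c(OCc9ccccc9)cc(OCc9ccccc9)cc2O1 | intermediate
13 | (4R)-4-aryl-5,7-bis(benzyloxy)-4H-chromen-2-yl diphenyl phosphate | O=P(Oc8ccccc8)(Oc8ccccc8)OC1=C[C@@H](c3c(OCc9ccccc9)cc(OCc9ccccc9)c4c3O[C@H](c3ccc(OCc9ccccc9)c(OCc9ccccc9)c3)[C@H](OCc9ccccc9)C4)c2c(OCc9ccccc9)cc(OCc9ccccc9)cc2O1 | intermediate
14 | 3,4-bis(benzyloxy)phenylboronic acid | OB(O)c1ccc(OCc9ccccc9)c(OCc9ccccc9)c1 | starting material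
15 | (4R)-2-[3,4-bis(benzyloxy)phenyl]-4-aryl-5,7-bis(benzyloxy)-4H-chromene | C1(c5ccc(OCc9ccccc9)c(OCc9ccccc9)c5)=C[C@@H](c3c(OCc9ccccc9)cc(OCc9ccccc9)c4c3O[C@H](c3ccc(OCc9ccccc9)c(OCc9ccccc9)c3)[C@H](OCc9ccccc9)C4)c2c(OCc9ccccc9)cc(OCc9ccccc9)cc2O1 | intermediate
16 | C3 alkylborane (boron trans to ring B and ring D; drawn as the monoalkylborane) | [C@H]1(c5ccc(OCc9ccccc9)c(OCc9ccccc9)c5)[C@H](B)[C@@H](c3c(OCc9ccccc9)cc(OCc9ccccc9)c4c3O[C@H](c3ccc(OCc9ccccc9)c(OCc9ccccc9)c3)[C@H](OCc9ccccc9)C4)c2c(OCc9ccccc9)cc(OCc9ccccc9)cc2O1 | intermediate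
17 | (2S,3R,4R)-chroman-3-ol (2,4-cis, 3-OH trans to both aryl groups) | [C@H]1(c5ccc(OCc9ccccc9)c(OCc9ccccc9)c5)[C@H](O)[C@@H](c3c(OCc9ccccc9)cc(OCc9ccccc9)c4c3O[C@H](c3ccc(OCc9ccccc9)c(OCc9ccccc9)c3)[C@H](OCc9ccccc9)C4)c2c(OCc9ccccc9)cc(OCc9ccccc9)cc2O1 | intermediate
18 | (2S,4R)-chroman-3-one | [C@H]1(c5ccc(OCc9ccccc9)c(OCc9ccccc9)c5)C(=O)[C@@H](c3c(OCc9ccccc9)cc(OCc9ccccc9)c4c3O[C@H](c3ccc(OCc9ccccc9)c(OCc9ccccc9)c3)[C@H](OCc9ccccc9)C4)c2c(OCc9ccccc9)cc(OCc9ccccc9)cc2O1 | intermediate
19 | (2S,3S,4R)-chroman-3-ol, all-cis nona-O-benzyl dimer | [C@H]1(c5ccc(OCc9ccccc9)c(OCc9ccccc9)c5)[C@@H](O)[C@@H](c3c(OCc9ccccc9)cc(OCc9ccccc9)c4c3O[C@H](c3ccc(OCc9ccccc9)c(OCc9ccccc9)c3)[C@H](OCc9ccccc9)C4)c2c(OCc9ccccc9)cc(OCc9ccccc9)cc2O1 | intermediate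
20 | nona-O-benzyl dimer with (4S)-hydroxyl at C4(F) | [C@H]1(c5ccc(OCc9ccccc9)c(OCc9ccccc9)c5)[C@@H](O)[C@@H](c3c(OCc9ccccc9)cc(OCc9ccccc9)c4c3O[C@H](c3ccc(OCc9ccccc9)c(OCc9ccccc9)c3)[C@H](OCc9ccccc9)[C@H]4O)c2c(OCc9ccccc9)cc(OCc9ccccc9)cc2O1 | intermediate
21 | CNP0114173.1 | Oc1cc(O)c2c(c1)O[C@@H](c1ccc(O)c(O)c1)[C@@H](O)[C@H]2c1c(O)cc(O)c2c1O[C@H](c1ccc(O)c(O)c1)[C@H](O)[C@H]2O | target

**Step count and risks**

Total: 15 steps. Longest linear sequence: 14 steps (steps 1–4 and 6–15, from (−)-epicatechin).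

Steps most likely to fail:

1. Step 8. The C2 methylene may migrate in place of the ring A carbon, since the two ethers are meta to the migrating carbon and do not assist it. The peracid may also oxidise rings D and E before the conjugated ketone reacts. Fallback: lactone 12 is assembled without oxygen insertion. Bromide 4 is converted (n-BuLi, THF, −78 °C; B(OMe)3; aqueous NH4Cl) into 8-borono-3,5,7,3',4'-penta-O-benzylepicatechin F1. Commercial 5,7-dihydroxycoumarin is benzylated (BnBr, K2CO3, DMF) to 5,7-bis(benzyloxy)coumarin F2. Rhodium-catalysed asymmetric 1,4-addition of F1 to F2 (Rh(acac)(C2H4)2, (S)-SEGPHOS with the hand matched to the (4R) product, dioxane/H2O, 60 °C; Hayashi–Miyaura reaction) should give 12, and the route continues from 12 at step 9.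

2. Step 7. Formate may reduce the aryl–palladium bond before the enone inserts, because the β-carbon carries a di-ortho-substituted aryl group. Conjugate reduction of the enone and weak face selection are the other failure modes. Fallback: the ring is closed by rhodium with no hydride donor present. Bromide 8 undergoes Miyaura borylation (PdCl2(dppf), B2pin2, KOAc, dioxane, 90 °C) to 2-(pinacolatoboryl)-3,5-bis(benzyloxy)acetophenone F3. Condensation with aldehyde 6 (pyrrolidine, MeOH/THF, 40 °C) gives the boryl chalcone F4. Asymmetric intramolecular 1,4-addition ([RhCl(cod)]2, enantiopure BINAP, aqueous K3PO4, dioxane, 60 °C) closes the five-membered ring and returns to 10.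

3. Step 14. A second hydride abstraction may turn the new carbinol into the C4(F) ketone, and hydride abstraction at the upper C4–H may compete. Fallback: the oxygen is introduced as an ester that resists further oxidation. From 19, DDQ in CH2Cl2/AcOH should give the C4(F) acetate F5, with acetate adding trans to O3(F). Methanolysis (K2CO3, MeOH/THF, 0 °C) then releases 20.

**Further compounds**

F1 | step 8 | 8-borono-3,5,7,3',4'-penta-O-benzylepicatechin | OB(O)c1c(OCc9ccccc9)cc(OCc9ccccc9)c2c1O[C@H](c1ccc(OCc9ccccc9)c(OCc9ccccc9)c1)[C@H](OCc9ccccc9)C2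
F2 | step 8 | 5,7-bis(benzyloxy)coumarin | O=C1C=Cc2c(OCc9ccccc9)cc(OCc9ccccc9)cc2O1
F3 | step 7 | 2-(pinacolatoboryl)-3,5-bis(benzyloxy)acetophenone | CC(=O)c1cc(OCc9ccccc9)cc(OCc9ccccc9)c1B1OC(C)(C)C(C)(C)O1
F4 | step 7 | (E)-2'-(pinacolatoboryl)chalcone from 6 and F3 | O=C(/C=C/c1c(OCc9ccccc9)cc(OCc9ccccc9)c2c1O[C@H](c1ccc(OCc9ccccc9)c(OCc9ccccc9)c1)[C@H](OCc9ccccc9)C2)c1cc(OCc9ccccc9)cc(OCc9ccccc9)c1B1OC(C)(C)C(C)(C)O1
F5 | step 14 | nona-O-benzyl dimer with (4S)-acetoxy group at C4(F) | [C@H]1(c5ccc(OCc9ccccc9)c(OCc9ccccc9)c5)[C@@H](O)[C@@H](c3c(OCc9ccccc9)cc(OCc9ccccc9)c4c3O[C@H](c3ccc(OCc9ccccc9)c(OCc9ccccc9)c3)[C@H](OCc9ccccc9)[C@H]4OC(C)=O)c2c(OCc9ccccc9)cc(OCc9ccccc9)cc2O1
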